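Assumption: locants C1–C15 in the text follow guaiane numbering of the target (C1/C5 ring fusion, C4 and C10 methyl-bearing, C7 isopropyl-bearing, C8 ester-bearing); α is the face of H-1.

**Retrosynthetic overview**
1. Target ⇐ phenolic pivalate; oxirane ⇐ hydroxyl-directed epoxidation of the C3=C4 alkene; alkene ⇐ C4 ketone (enol triflate, methyl coupling); ester ⇐ 8β-alcohol + protected 3-hydroxy-4-methoxybenzoyl chloride built from catechol.
2. 8β-OH ⇐ directed reduction of a C8 ketone ⇐ oxidation of the 8α-alcohol, which is carried equatorial through the ring closure.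
3. Key step: the C1–C10 bond by a SmI2 ketyl radical 7-endo cyclisation onto a 2-alkylcyclopentenone; it closes the seven-membered ring and sets C10 and C1 (C5 by equilibration).
4. Cyclisation substrate ⇐ proline aldol with acetone ⇐ enamine-catalysed α-alkylation of 3-methylbutanal with 2-(bromomethyl)cyclopentenone ⇐ cyclopentenone + formaldehyde.
5. Ring order: five-membered ring (from cyclopentenone) → seven-membered ring (radical step) → oxirane (last).

**Route**

Step 1
Reactants: 1 cyclopent-2-en-1-one; 2 formaldehyde (37% aqueous)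
Product: 3 2-(hydroxymethyl)cyclopent-2-en-1-one
Conditions: imidazole (0.1 equiv), THF/H2O 1:1, rt
Reagents that add atoms: none
Why: Morita–Baylis–Hillman reaction of the enone with formaldehyde under nucleophilic catalysis; no stereocentre is formed.

Step 2
Reactants: 3 2-(hydroxymethyl)cyclopent-2-en-1-one
Product: 4 2-(bromomethyl)cyclopent-2-en-1-one
Conditions: PBr3 (0.4 equiv), Et2O, 0 °C
Reagents that add atoms: phosphorus tribromide, BrP(Br)Br
Why: Bromodehydroxylation of a primary allylic alcohol (SN2 on the phosphite ester); no stereocentre.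

Step 3
Reactants: 4 2-(bromomethyl)cyclopent-2-en-1-one; 5 3-methylbutanal
Product: 6 (2R)-3-methyl-2-[(5-oxocyclopent-1-en-1-yl)methyl]butanal
Conditions: 5 (2 equiv), (R)-α,α-diphenylprolinol trimethylsilyl ether (20 mol %), DMAP (20 mol %), NaHCO3 (1.5 equiv), CH2Cl2, 0 °C
Reagents that add atoms: none
Why: Enamine-catalysed asymmetric α-alkylation of an aldehyde with a 2-(bromomethyl) Michael acceptor (SN2′/SN2′ relay through the DMAP allylic ammonium salt); the (E)-enamine reacts on the face not shielded by the diphenyl(silyloxy)methyl group, which sets C7 as R.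

Step 4
Reactants: 6 (2R)-3-methyl-2-[(5-oxocyclopent-1-en-1-yl)methyl]butanal; 7 acetone
Product: 8 2-[(2R,3S)-3-hydroxy-5-oxo-2-(propan-2-yl)hexyl]cyclopent-2-en-1-one
Conditions: D-proline (30 mol %), acetone/DMSO 1:4, rt
Reagents that add atoms: none
Why: Proline-catalysed direct enamine aldol addition; D-proline directs acetone to the aldehyde face that gives 3S (catalyst control against the weak Felkin bias), deliberately the C8 epimer whose hydroxyl is equatorial in the next step.

Step 5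
Reactants: 8 2-[(2R,3S)-3-hydroxy-5-oxo-2-(propan-2-yl)hexyl]cyclopent-2-en-1-one
Product: 10 (3aR,4R,6S,7R,8aS)-4,6-dihydroxy-4-methyl-7-(propan-2-yl)-3,3a,4,5,6,7,8,8a-octahydroazulen-1(2H)-one, via cis-fused 8a-epimer 9 (not isolated)
Conditions: SmI2 (2.5 equiv), HMPA (10 equiv), t-BuOH (2 equiv), THF, −78 to 0 °C; then K2CO3 (cat.), MeOH, rt
Reagents that add atoms: none
Why: SmI2 ketyl–olefin radical cyclisation in the 7-endo mode onto the enone β-carbon through a chair-like transition state with isopropyl, free hydroxyl and the HMPA-loaded O–Sm group equatorial and methyl axial, which sets C10 (OH α, Me β) and C1 (H α); base equilibration of the α-keto centre then gives the more stable trans ring fusion (H-5 β).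

Step 6
Reactants: 10 (3aR,4R,6S,7R,8aS)-4,6-dihydroxy-4-methyl-7-(propan-2-yl)-3,3a,4,5,6,7,8,8a-octahydroazulen-1(2H)-one
Product: 11 (3aR,4R,7R,8aS)-4-hydroxy-4-methyl-7-(propan-2-yl)-3,3a,4,5,8,8a-hexahydroazulene-1,6(2H,7H)-dione
Conditions: Dess–Martin periodinane (1.3 equiv), CH2Cl2, 0 °C to rt
Reagents that add atoms: none
Why: Dess–Martin oxidation of the only secondary alcohol (the tertiary one is inert); it erases the temporary C8 configuration and gives a β-hydroxy ketone without touching C7.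

Step 7
Reactants: 11 (3aR,4R,7R,8aS)-4-hydroxy-4-methyl-7-(propan-2-yl)-3,3a,4,5,8,8a-hexahydroazulene-1,6(2H,7H)-dione
Product: 12 (3aR,4R,6R,7R,8aS)-4,6-dihydroxy-4-methyl-7-(propan-2-yl)-3,3a,4,5,6,7,8,8a-octahydroazulen-1(2H)-one
Conditions: Me4NBH(OAc)3 (5 equiv), MeCN/AcOH 1:1, −30 °C
Reagents that add atoms: none
Why: Evans–Saksena hydroxyl-directed reduction: hydride is delivered from the borohydride bound to the C10 hydroxyl on the α-face (the β-face is also blocked by the syn-axial methyl and the isopropyl), giving the 1,3-anti diol with 8β-OH (R); the cyclopentanone is not reduced by this reagent.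

Step 8
Reactants: 13 benzene-1,2-diol (catechol)
Product: 15 2-methoxyphenyl 2,2-dimethylpropanoate, via guaiacol 14 (not isolated)
Conditions: MeI (1.0 equiv), K2CO3 (1.1 equiv), acetone, reflux; then pivaloyl chloride (1.2 equiv), K2CO3 (1.5 equiv), rt
Reagents that add atoms: iodomethane, CI; pivaloyl chloride, CC(C)(C)C(Cl)=O
Why: Williamson mono-O-methylation followed by O-acylation of the remaining phenol in one pot (veratrole and the dipivalate are removed by chromatography); no stereocentre.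

Step 9
Reactants: 15 2-methoxyphenyl 2,2-dimethylpropanoate
Product: 16 3-[(2,2-dimethylpropanoyl)oxy]-4-methoxybenzoyl chloride
Conditions: (COCl)2 (2 equiv), AlCl3 (1.2 equiv), CH2Cl2, 0 °C; ice/CaCl2 quench at 0 °C; crystallise from hexane
Reagents that add atoms: oxalyl chloride, O=C(Cl)C(Cl)=O
Why: Friedel–Crafts chlorocarbonylation with oxalyl chloride goes para to the methoxy group (the acyloxy oxygen is the weaker donor), and the aroyl chloride survives a short cold quench, so it is isolated as the acylating agent itself; no stereocentre.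

Step 10
Reactants: 12 (3aR,4R,6R,7R,8aS)-4,6-dihydroxy-4-methyl-7-(propan-2-yl)-3,3a,4,5,6,7,8,8a-octahydroazulen-1(2H)-one; 16 3-[(2,2-dimethylpropanoyl)oxy]-4-methoxybenzoyl chloride
Product: 17 (3aR,4R,6R,7R,8aS)-4-hydroxy-4-methyl-1-oxo-7-(propan-2-yl)decahydroazulen-6-yl 3-[(2,2-dimethylpropanoyl)oxy]-4-methoxybenzoate
Conditions: 16 (1.5 equiv), Et3N (3 equiv), DMAP (0.2 equiv), CH2Cl2, 40 °C
Reagents that add atoms: none
Why: DMAP-catalysed acylation of the alcohol by the aroyl chloride; only the secondary hydroxyl reacts (the tertiary one is inert) and C8 keeps its configuration because the C–O bond is not broken.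

Step 11
Reactants: 17 (3aR,4R,6R,7R,8aS)-4-hydroxy-4-methyl-1-oxo-7-(propan-2-yl)decahydroazulen-6-yl 3-[(2,2-dimethylpropanoyl)oxy]-4-methoxybenzoate
Product: 18 (3aR,4R,6R,7R,8aS)-4-hydroxy-4-methyl-7-(propan-2-yl)-1-(trifluoromethanesulfonyloxy)-3,3a,4,5,6,7,8,8a-octahydroazulen-6-yl 3-[(2,2-dimethylpropanoyl)oxy]-4-methoxybenzoate
Conditions: KN(SiMe3)2 (2.2 equiv), THF, −78 °C; Comins' reagent (1.2 equiv), −78 to −40 °C; then AcOH
Reagents that add atoms: N-(5-chloropyridin-2-yl)-1,1,1-trifluoro-N-(trifluoromethanesulfonyl)methanesulfonamide, Clc1ccc(nc1)N(S(=O)(=O)C(F)(F)F)S(=O)(=O)C(F)(F)F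
Why: Kinetic enolisation at the unhindered C3 methylene (not at the ring-fusion C5–H) and O-triflation give the C3=C4 enol triflate; the second equivalent of base only parks the tertiary hydroxyl as its alkoxide.

Step 12
Reactants: 18 (3aR,4R,6R,7R,8aS)-4-hydroxy-4-methyl-7-(propan-2-yl)-1-(trifluoromethanesulfonyloxy)-3,3a,4,5,6,7,8,8a-octahydroazulen-6-yl 3-[(2,2-dimethylpropanoyl)oxy]-4-methoxybenzoate
Product: 19 (3aR,4R,6R,7R,8aS)-4-hydroxy-1,4-dimethyl-7-(propan-2-yl)-3,3a,4,5,6,7,8,8a-octahydroazulen-6-yl 3-[(2,2-dimethylpropanoyl)oxy]-4-methoxybenzoate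
Conditions: Me4Sn (3 equiv), Pd(PPh3)4 (5 mol %), LiCl (3 equiv), THF, 65 °C
Reagents that add atoms: tetramethylstannane, C[Sn](C)(C)C
Why: Stille cross-coupling of the enol triflate installs the C4 methyl with the alkene fixed at C3=C4; neutral conditions leave both esters and the free hydroxyl alone.

Step 13
Reactants: 19 (3aR,4R,6R,7R,8aS)-4-hydroxy-1,4-dimethyl-7-(propan-2-yl)-3,3a,4,5,6,7,8,8a-octahydroazulen-6-yl 3-[(2,2-dimethylpropanoyl)oxy]-4-methoxybenzoate
Product: 20 (1R,3R,4S,5S,7R,8R,10R)-3,4-epoxy-10-hydroxyguaian-8-yl 3-[(2,2-dimethylpropanoyl)oxy]-4-methoxybenzoate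
Conditions: VO(acac)2 (5 mol %), t-BuOOH (1.5 equiv), CH2Cl2, 0 °C to rt
Reagents that add atoms: tert-butyl hydroperoxide, CC(C)(C)OO
Why: Hydroxyl-directed vanadium-catalysed epoxidation: the 10α-hydroxyl binds the metal and delivers oxygen to the α-face of the trisubstituted alkene (the β-face is also shielded by the C10 methyl), setting C3 and C4.

Step 14
Reactants: 20 (1R,3R,4S,5S,7R,8R,10R)-3,4-epoxy-10-hydroxyguaian-8-yl 3-[(2,2-dimethylpropanoyl)oxy]-4-methoxybenzoate
Product: 21 (1R,3R,4S,5S,7R,8R,10R)-3,4-epoxy-10-hydroxyguaian-8-yl 3-hydroxy-4-methoxybenzoate (CNP0264062.2)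
Conditions: K2CO3 (0.2 equiv), MeOH, 0 °C to rt
Reagents that add atoms: none
Why: Base-catalysed transesterification removes the phenolic pivalate, which is far more reactive than the electron-rich benzoate of a hindered secondary alcohol; the epoxide and all stereocentres are untouched.

**Compound list**
1 | cyclopent-2-en-1-one | O=C1C=CCC1 | starting material
2 | formaldehyde (37% aqueous) | C=O | starting material
3 | 2-(hydroxymethyl)cyclopent-2-en-1-one | O=C1CCC=C1CO | intermediate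
4 | 2-(bromomethyl)cyclopent-2-en-1-one | O=C1CCC=C1CBr | intermediate
5 | 3-methylbutanal | CC(C)CC=O | starting material
6 | (2R)-3-methyl-2-[(5-oxocyclopent-1-en-1-yl)methyl]butanal | O=C1CCC=C1C[C@@H](C=O)C(C)C | intermediate
7 | acetone | CC(C)=O | starting material
8 | 2-[(2R,3S)-3-hydroxy-5-oxo-2-(propan-2-yl)hexyl]cyclopent-2-en-1-one | CC(=O)C[C@H](O)[C@H](CC1=CCCC1=O)C(C)C | intermediate
9 | (3aR,4R,6S,7R,8aR)-4,6-dihydroxy-4-methyl-7-(propan-2-yl)-3,3a,4,5,6,7,8,8a-octahydroazulen-1(2H)-one (cis-fused) | O[C@H]1C[C@@](C)(O)[C@@H]2CCC(=O)[C@@H]2C[C@@H]1C(C)C | intermediate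
10 | (3aR,4R,6S,7R,8aS)-4,6-dihydroxy-4-methyl-7-(propan-2-yl)-3,3a,4,5,6,7,8,8a-octahydroazulen-1(2H)-one (trans-fused, 8α-OH) | O[C@H]1C[C@@](C)(O)[C@@H]2CCC(=O)[C@H]2C[C@@H]1C(C)C | intermediate
11 | (3aR,4R,7R,8aS)-4-hydroxy-4-methyl-7-(propan-2-yl)-3,3a,4,5,8,8a-hexahydroazulene-1,6(2H,7H)-dione | O=C1C[C@@](C)(O)[C@@H]2CCC(=O)[C@H]2C[C@@H]1C(C)C | intermediate
12 | (3aR,4R,6R,7R,8aS)-4,6-dihydroxy-4-methyl-7-(propan-2-yl)-3,3a,4,5,6,7,8,8a-octahydroazulen-1(2H)-one (8β-OH) | O[C@@H]1C[C@@](C)(O)[C@@H]2CCC(=O)[C@H]2C[C@@H]1C(C)C | intermediate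
13 | benzene-1,2-diol (catechol) | Oc1ccccc1O | starting material
14 | 2-methoxyphenol (guaiacol) | COc1ccccc1O | intermediate
15 | 2-methoxyphenyl 2,2-dimethylpropanoate | COc1ccccc1OC(=O)C(C)(C)C | intermediate
16 | 3-[(2,2-dimethylpropanoyl)oxy]-4-methoxybenzoyl chloride | COc1ccc(C(Cl)=O)cc1OC(=O)C(C)(C)C | intermediate
17 | (3aR,4R,6R,7R,8aS)-4-hydroxy-4-methyl-1-oxo-7-(propan-2-yl)decahydroazulen-6-yl 3-[(2,2-dimethylpropanoyl)oxy]-4-methoxybenzoate | COc1ccc(C(=O)O[C@@H]2C[C@@](C)(O)[C@@H]3CCC(=O)[C@H]3C[C@@H]2C(C)C)cc1OC(=O)C(C)(C)C | intermediate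
18 | (3aR,4R,6R,7R,8aS)-4-hydroxy-4-methyl-7-(propan-2-yl)-1-(trifluoromethanesulfonyloxy)-3,3a,4,5,6,7,8,8a-octahydroazulen-6-yl 3-[(2,2-dimethylpropanoyl)oxy]-4-methoxybenzoate | COc1ccc(C(=O)O[C@@H]2C[C@@](C)(O)[C@@H]3CC=C(OS(=O)(=O)C(F)(F)F)[C@H]3C[C@@H]2C(C)C)cc1OC(=O)C(C)(C)C | intermediate
19 | (3aR,4R,6R,7R,8aS)-4-hydroxy-1,4-dimethyl-7-(propan-2-yl)-3,3a,4,5,6,7,8,8a-octahydroazulen-6-yl 3-[(2,2-dimethylpropanoyl)oxy]-4-methoxybenzoate | COc1ccc(C(=O)O[C@@H]2C[C@@](C)(O)[C@@H]3CC=C(C)[C@H]3C[C@@H]2C(C)C)cc1OC(=O)C(C)(C)C | intermediate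
20 | (1R,3R,4S,5S,7R,8R,10R)-3,4-epoxy-10-hydroxyguaian-8-yl 3-[(2,2-dimethylpropanoyl)oxy]-4-methoxybenzoate (3α,4α-epoxide, 1αH, 5βH) | COc1ccc(C(=O)O[C@@H]2C[C@@](C)(O)[C@@H]3C[C@H]4O[C@@]4(C)[C@H]3C[C@@H]2C(C)C)cc1OC(=O)C(C)(C)C | intermediate
21 | (1R,3R,4S,5S,7R,8R,10R)-3,4-epoxy-10-hydroxyguaian-8-yl 3-hydroxy-4-methoxybenzoate | COc1ccc(C(=O)O[C@@H]2C[C@@](C)(O)[C@@H]3C[C@H]4O[C@@]4(C)[C@H]3C[C@@H]2C(C)C)cc1O | target

**Totals**
Total step count: 14. Longest linear sequence: 12 steps (steps 1–7 and 10–14).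

**Three steps most likely to fail**

Step 5 (the radical ring closure). Simple enone reduction or the wrong face of attack would ruin C1/C10. The fallback sets out from 6 and comes back at 11, so steps 4–6 are skipped. Aldehyde 6 is treated with 2-(trimethylsilyloxy)propene (large excess), tert-dodecanethiol (2 mol %) and di-tert-butyl hyponitrite in benzene at 40 °C. This is a thiol-catalysed radical-chain hydroacylation relayed into a Giese closure: the acyl radical of 6 adds to the enol ether CH2, and the tertiary α-silyloxy radical closes 7-endo onto the enone. The product is the silyl ether (3aR,4R,7R,8aS)-4-methyl-7-(propan-2-yl)-4-(trimethylsilyloxy)-3,3a,4,5,8,8a-hexahydroazulene-1,6(2H,7H)-dione F1. Aqueous citric acid in THF cleaves the silyl ether and gives 11. C10 selectivity in this variant is uncertain, so any C4-epimer has to be removed by chromatography.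

Step 3 (asymmetric alkylation with a cyclic bromo-enone not yet used in this reaction type). The fallback sets out from 5 (with 4) and comes back at 6, using an auxiliary instead of a catalyst. Aldehyde 5 is condensed with (2S)-2-(methoxymethyl)pyrrolidin-1-amine to the hydrazone (E)-N-[(2S)-2-(methoxymethyl)pyrrolidin-1-yl]-3-methylbutan-1-imine F2. Deprotonation with LiN(iPr)2 (THF, −78 °C) and alkylation with 4 at −100 °C gives 2-{(2R)-2-[(E)-{[(2S)-2-(methoxymethyl)pyrrolidin-1-yl]imino}methyl]-3-methylbutyl}cyclopent-2-en-1-one F3. Aqueous oxalic acid cleaves the hydrazone without racemisation and returns 6.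

Step 4 (aldol against the substrate's Felkin bias). The fallback sets out from 6 and comes back at 8, using reagent control. (−)-B-Methallyldiisopinocampheylborane (Et2O, −78 °C; NaBO3 work-up) adds to the aldehyde of 6 and gives 2-[(2R,3S)-3-hydroxy-5-methyl-2-(propan-2-yl)hex-5-en-1-yl]cyclopent-2-en-1-one F4. Selective ozonolysis of its electron-rich 1,1-disubstituted alkene (O3, CH2Cl2/MeOH, −78 °C, Sudan red end point; Me2S) returns 8.

**Further compounds**
F1 | step 5 | (3aR,4R,7R,8aS)-4-methyl-7-(propan-2-yl)-4-(trimethylsilyloxy)-3,3a,4,5,8,8a-hexahydroazulene-1,6(2H,7H)-dione | O=C1C[C@@](C)(O[Si](C)(C)C)[C@@H]2CCC(=O)[C@H]2C[C@@H]1C(C)C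
F2 | step 3 | (E)-N-[(2S)-2-(methoxymethyl)pyrrolidin-1-yl]-3-methylbutan-1-imine | CC(C)C/C=N/N1CCC[C@H]1COC
F3 | step 3 | 2-{(2R)-2-[(E)-{[(2S)-2-(methoxymethyl)pyrrolidin-1-yl]imino}methyl]-3-methylbutyl}cyclopent-2-en-1-one | CC(C)[C@@H](CC1=CCCC1=O)/C=N/N1CCC[C@H]1COC
F4 | step 4 | 2-[(2R,3S)-3-hydroxy-5-methyl-2-(propan-2-yl)hex-5-en-1-yl]cyclopent-2-en-1-one | CC(=C)C[C@H](O)[C@H](CC1=CCCC1=O)C(C)C
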